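**Retrosynthetic overview**

1. Feature: on ring A the prenylated carbon C8 is para to O5, and on ring B the prenylated carbon C3' is ortho to O4', so each C-prenyl bond can be traced back to an allyl ether on that oxygen through [3,3] shifts. The remaining (2R,3R)-3-hydroxychroman-4-one core, with rings A, B and C intact, is (+)-aromadendrin.
2. Target ⇒ removal of the acetals on O3 and O7 and of the O4' methyl group ⇒ a 5,4'-diol that already carries both prenyl groups.
3. Key disconnection: C8–CH2 (Claisen then Cope, O5 → C6 → C8) and C3'–CH2 (ortho-Claisen of a 1,1-dimethylallyl ether, O4' → C3') ⇒ a 5-O-prenyl / 4'-O-(1,1-dimethylallyl) bis-ether.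
4. Bis-ether ⇒ Mitsunobu prenylation of O5, acetal on O3, Lindlar reduction, copper-catalysed tert-propargylation of O4', acetal on O7 ⇒ aromadendrin.
5. Ring order: no ring is formed anywhere in the route. Rings A, B and C and both stereocentres are bought with the starting material and only have to be preserved.

Key step: step 6

Remark: (+)-aromadendrin is taken as purchasable as the single (2R,3R) enantiomer. O5 is alkylated with 3-methylbut-2-en-1-ol under redox-condensation conditions rather than with an allyl halide and base, because carbonate bases can open ring C of 3-oxygenated flavanones and scramble C2 and C3.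

**Route**

Step 1
Reactants: 1 (+)-aromadendrin, (2R,3R)-3,5,7-trihydroxy-2-(4-hydroxyphenyl)chroman-4-one; 2 chloromethyl methyl ether
Product: 3 (2R,3R)-3,5-dihydroxy-2-(4-hydroxyphenyl)-7-(methoxymethoxy)chroman-4-one
Conditions: MOMCl (1.05 equiv), i-Pr2NEt (1.2 equiv), THF/CH2Cl2, 0 °C
Reagents that add atoms: chloromethyl methyl ether (2), COCCl
Why: Williamson-type O-alkylation with an α-chloro ether: the 7-OH is the most acidic phenol (a vinylogous acid through the C4 carbonyl), so with about one equivalent of amine base only the 7-phenoxide should be alkylated, while the chelated 5-OH, the less acidic 4'-OH and the secondary 3-OH stay free and C2 and C3 are not disturbed at 0 °C.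

Step 2
Reactants: 3 (2R,3R)-3,5-dihydroxy-2-(4-hydroxyphenyl)-7-(methoxymethoxy)chroman-4-one; 4 2-methylbut-3-yn-2-ol
Product: 6 (2R,3R)-3,5-dihydroxy-7-(methoxymethoxy)-2-[4-(2-methylbut-3-yn-2-yloxy)phenyl]chroman-4-one, via 2-methylbut-3-yn-2-yl trifluoroacetate 5 (not isolated)
Conditions: 4, (CF3CO)2O, DBU, MeCN, −5 °C; then 3, DBU, CuCl2·2H2O (1 mol%), MeCN, 0 °C
Reagents that add atoms: 2-methylbut-3-yn-2-ol (4), C#CC(C)(C)O
Why: Copper-catalysed propargylic etherification: the trifluoroacetate 5 formed in the flask gives a copper acetylide/allenylidene that is captured at its tertiary carbon by the only unhindered, non-chelated phenoxide (O4'), while the peri-chelated 5-OH and the C3 alcohol are far poorer nucleophiles at 0 °C.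

Step 3
Reactants: 6 (2R,3R)-3,5-dihydroxy-7-(methoxymethoxy)-2-[4-(2-methylbut-3-yn-2-yloxy)phenyl]chroman-4-one
Product: 7 (2R,3R)-3,5-dihydroxy-7-(methoxymethoxy)-2-[4-(2-methylbut-3-en-2-yloxy)phenyl]chroman-4-one
Conditions: H2 (1 atm), Pd/CaCO3 poisoned with Pb(OAc)2 (Lindlar catalyst), quinoline, EtOAc, rt
Reagents that add atoms: none
Why: Lindlar semihydrogenation: the poisoned palladium surface should reduce the terminal alkyne to the vinyl group and stop there, leaving the aryl ketone, the benzylic C2–O bond and the acetal untouched.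

Step 4
Reactants: 7 (2R,3R)-3,5-dihydroxy-7-(methoxymethoxy)-2-[4-(2-methylbut-3-en-2-yloxy)phenyl]chroman-4-one; 2 chloromethyl methyl ether
Product: 8 (2R,3R)-5-hydroxy-3,7-bis(methoxymethoxy)-2-[4-(2-methylbut-3-en-2-yloxy)phenyl]chroman-4-one
Conditions: MOMCl, i-Pr2NEt, CH2Cl2, 0 °C to rt
Reagents that add atoms: chloromethyl methyl ether (2), COCCl
Why: Acetal protection of a secondary alcohol by SN1-like O-alkylation with MOMCl and a hindered amine: the C3 alcohol should react while the 5-OH, locked in a hydrogen bond to the C4 carbonyl, does not, and the amine is too weak to enolise C3 or to harm the tertiary allyl ether.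

Step 5
Reactants: 8 (2R,3R)-5-hydroxy-3,7-bis(methoxymethoxy)-2-[4-(2-methylbut-3-en-2-yloxy)phenyl]chroman-4-one; 9 3-methylbut-2-en-1-ol
Product: 10 (2R,3R)-3,7-bis(methoxymethoxy)-2-[4-(2-methylbut-3-en-2-yloxy)phenyl]-5-(3-methylbut-2-en-1-yloxy)chroman-4-one
Conditions: 9, PPh3, DIAD, THF, 0 °C to rt
Reagents that add atoms: 3-methylbut-2-en-1-ol (9), CC(C)=CCO
Why: Mitsunobu etherification: the chelated 5-OH is acidic enough to protonate the betaine and then displaces the activated primary allylic alcohol by SN2 at its CH2 carbon under neutral conditions, which avoids a base-induced retro-oxa-Michael opening of ring C and leaves the heat-sensitive tertiary allyl ether alone at room temperature.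

Step 6
Reactants: 10 (2R,3R)-3,7-bis(methoxymethoxy)-2-[4-(2-methylbut-3-en-2-yloxy)phenyl]-5-(3-methylbut-2-en-1-yloxy)chroman-4-one
Product: 15 (2R,3R)-5-hydroxy-2-[4-hydroxy-3-(3-methylbut-2-en-1-yl)phenyl]-3,7-bis(methoxymethoxy)-8-(3-methylbut-2-en-1-yl)chroman-4-one, via C6 ortho-dienone 11 (not isolated), via C8 para-dienone 12 (not isolated), via 8-prenyl 4'-ether 13 (not isolated), via ring B ortho-dienone 14 (not isolated)
Conditions: Eu(fod)3 (10 mol%), NaHCO3, PhCl, 85 °C, then 120 °C (fod = 6,6,7,7,8,8,8-heptafluoro-2,2-dimethyl-3,5-octanedionate)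
Reagents that add atoms: none
Why: Eu(fod)3 chelates the C4 carbonyl and the O5 ether oxygen and so accelerates the aromatic Claisen [3,3] shift of the prenyl ether to C6, the only free ortho carbon of O5 (the other is the ring-fusion carbon C4a), giving dienone 11, in which C6 is an sp3 CH carrying the inverted 1,1-dimethylallyl unit; a Cope [3,3] shift across C6–C7=C8 then delivers the CH2 terminus to C8 (12), enolisation gives phenol 13, and the ring B tertiary ether, which has no chelating neighbour, then undergoes the thermal ortho-Claisen shift at 120 °C through dienone 14 to the 3'-prenyl phenol. The closest known reaction types are the europium-catalysed para-Claisen–Cope rearrangement of 5-O-prenylflavonoids and the ortho-Claisen rearrangement of aryl 1,1-dimethylallyl ethers, both established on this substrate class and here run in one flask. No ring is closed and no stereocentre is formed; all shifts are concerted, suprafacial and neutral, so C2 and C3 are not touched. The step needs C8 and not C6 as the final site on ring A: in 11 the bulky tert-alkyl group is squeezed between the europium-bound C5 carbonyl and the C7 acetal oxygen and proton transfer is slow in aprotic chlorobenzene, so the Cope shift to the unsubstituted C8 should outrun enolisation, and the O7 acetal prevents chroman closure onto the new prenyl group. On ring B the single inversion of the tertiary allyl unit gives a normal prenyl group, and C3' and C5' are equivalent by rotation about the C2–C1' bond, so one product is expected. Solid NaHCO3 scavenges traces of acid that would otherwise ionise the tertiary ether or the acetals.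

Step 7
Reactants: 15 (2R,3R)-5-hydroxy-2-[4-hydroxy-3-(3-methylbut-2-en-1-yl)phenyl]-3,7-bis(methoxymethoxy)-8-(3-methylbut-2-en-1-yl)chroman-4-one; 16 iodomethane
Product: 17 (2R,3R)-5-hydroxy-2-[4-methoxy-3-(3-methylbut-2-en-1-yl)phenyl]-3,7-bis(methoxymethoxy)-8-(3-methylbut-2-en-1-yl)chroman-4-one
Conditions: MeI (1.2 equiv), K2CO3, acetone, rt
Reagents that add atoms: iodomethane (16), CI
Why: Williamson methylation: the free 4'-phenoxide should be methylated at room temperature while the 5-OH, hydrogen-bonded to and shielded by the C4 carbonyl, resists a near-stoichiometric amount of MeI, and both acetals are stable to base.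

Step 8
Reactants: 17 (2R,3R)-5-hydroxy-2-[4-methoxy-3-(3-methylbut-2-en-1-yl)phenyl]-3,7-bis(methoxymethoxy)-8-(3-methylbut-2-en-1-yl)chroman-4-one
Product: 18 (2R,3R)-3,5,7-trihydroxy-2-[4-methoxy-3-(3-methylbut-2-en-1-yl)phenyl]-8-(3-methylbut-2-en-1-yl)chroman-4-one (target)
Conditions: 3 M aq HCl, MeOH, 45 °C
Reagents that add atoms: none
Why: Acid-catalysed acetal exchange (MOM solvolysis) in methanol should release the 7-phenol and the 3-alcohol as dimethoxymethane, with the temperature kept moderate so that the prenyl alkenes are neither hydrochlorinated nor cyclised onto the neighbouring 7-OH, and with no pathway for epimerisation of C2 or C3 under acid.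

**Compound list**

1 | (+)-aromadendrin, (2R,3R)-3,5,7-trihydroxy-2-(4-hydroxyphenyl)chroman-4-one | Oc1ccc([C@H]2Oc3cc(O)cc(O)c3C(=O)[C@@H]2O)cc1 | starting material
2 | chloromethyl methyl ether | COCCl | starting material
3 | (2R,3R)-3,5-dihydroxy-2-(4-hydroxyphenyl)-7-(methoxymethoxy)chroman-4-one | Oc1ccc([C@H]2Oc3cc(OCOC)cc(O)c3C(=O)[C@@H]2O)cc1 | intermediate
4 | 2-methylbut-3-yn-2-ol | C#CC(C)(C)O | starting material
5 | 2-methylbut-3-yn-2-yl trifluoroacetate (formed in the flask) | C#CC(C)(C)OC(=O)C(F)(F)F | intermediate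
6 | (2R,3R)-3,5-dihydroxy-7-(methoxymethoxy)-2-[4-(2-methylbut-3-yn-2-yloxy)phenyl]chroman-4-one | C#CC(C)(C)Oc1ccc([C@H]2Oc3cc(OCOC)cc(O)c3C(=O)[C@@H]2O)cc1 | intermediate
7 | (2R,3R)-3,5-dihydroxy-7-(methoxymethoxy)-2-[4-(2-methylbut-3-en-2-yloxy)phenyl]chroman-4-one | C=CC(C)(C)Oc1ccc([C@H]2Oc3cc(OCOC)cc(O)c3C(=O)[C@@H]2O)cc1 | intermediate
8 | (2R,3R)-5-hydroxy-3,7-bis(methoxymethoxy)-2-[4-(2-methylbut-3-en-2-yloxy)phenyl]chroman-4-one | C=CC(C)(C)Oc1ccc([C@H]2Oc3cc(OCOC)cc(O)c3C(=O)[C@@H]2OCOC)cc1 | intermediate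
9 | 3-methylbut-2-en-1-ol | CC(C)=CCO | starting material
10 | (2R,3R)-3,7-bis(methoxymethoxy)-2-[4-(2-methylbut-3-en-2-yloxy)phenyl]-5-(3-methylbut-2-en-1-yloxy)chroman-4-one (key-step precursor) | C=CC(C)(C)Oc1ccc([C@H]2Oc3cc(OCOC)cc(OCC=C(C)C)c3C(=O)[C@@H]2OCOC)cc1 | intermediate
11 | C6 ortho-dienone, (2R,3R)-3,7-bis(methoxymethoxy)-6-(2-methylbut-3-en-2-yl)-2-[4-(2-methylbut-3-en-2-yloxy)phenyl]-2,3-dihydro-6H-chromene-4,5-dione (C6 unassigned) | C=CC(C)(C)Oc1ccc([C@H]2OC3=C(C(=O)[C@@H]2OCOC)C(=O)C(C(C)(C)C=C)C(OCOC)=C3)cc1 | intermediate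
12 | C8 para-dienone, (2R,3R)-3,7-bis(methoxymethoxy)-8-(3-methylbut-2-en-1-yl)-2-[4-(2-methylbut-3-en-2-yloxy)phenyl]-2,3-dihydro-8H-chromene-4,5-dione (C8 unassigned) | C=CC(C)(C)Oc1ccc([C@H]2OC3=C(C(=O)[C@@H]2OCOC)C(=O)C=C(OCOC)C3CC=C(C)C)cc1 | intermediate
13 | 8-prenyl 4'-ether, (2R,3R)-5-hydroxy-3,7-bis(methoxymethoxy)-8-(3-methylbut-2-en-1-yl)-2-[4-(2-methylbut-3-en-2-yloxy)phenyl]chroman-4-one | C=CC(C)(C)Oc1ccc([C@H]2Oc3c(CC=C(C)C)c(OCOC)cc(O)c3C(=O)[C@@H]2OCOC)cc1 | intermediate
14 | ring B ortho-dienone, (2R,3R)-5-hydroxy-3,7-bis(methoxymethoxy)-8-(3-methylbut-2-en-1-yl)-2-[3-(3-methylbut-2-en-1-yl)-4-oxocyclohexa-1,5-dien-1-yl]chroman-4-one (C3' unassigned) | O=C1C=CC([C@H]2Oc3c(CC=C(C)C)c(OCOC)cc(O)c3C(=O)[C@@H]2OCOC)=CC1CC=C(C)C | intermediate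
15 | (2R,3R)-5-hydroxy-2-[4-hydroxy-3-(3-methylbut-2-en-1-yl)phenyl]-3,7-bis(methoxymethoxy)-8-(3-methylbut-2-en-1-yl)chroman-4-one (key-step product) | Oc1ccc([C@H]2Oc3c(CC=C(C)C)c(OCOC)cc(O)c3C(=O)[C@@H]2OCOC)cc1CC=C(C)C | intermediate
16 | iodomethane | CI | starting material
17 | (2R,3R)-5-hydroxy-2-[4-methoxy-3-(3-methylbut-2-en-1-yl)phenyl]-3,7-bis(methoxymethoxy)-8-(3-methylbut-2-en-1-yl)chroman-4-one | COc1ccc([C@H]2Oc3c(CC=C(C)C)c(OCOC)cc(O)c3C(=O)[C@@H]2OCOC)cc1CC=C(C)C | intermediate
18 | (2R,3R)-3,5,7-trihydroxy-2-[4-methoxy-3-(3-methylbut-2-en-1-yl)phenyl]-8-(3-methylbut-2-en-1-yl)chroman-4-one | COc1ccc([C@H]2Oc3c(CC=C(C)C)c(O)cc(O)c3C(=O)[C@@H]2O)cc1CC=C(C)C | target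

**Step count**

Total steps: 8. Longest linear sequence: 8 steps, from 1 to 18.

**Steps most likely to fail**

Step 6. Two processes may go wrong. The Lewis acid may ionise the tertiary allyl ether on ring B before it rearranges, with loss of the five-carbon unit. The C6 dienone may also enolise before the Cope shift, which strands the allyl unit on C6 in its inverted form. Fallback: the two rearrangements are staged, so that the ring B ether never meets the lanthanide. It sets out from 8, which is heated without Lewis acid (PhCl, NaHCO3, 120 °C) for the thermal ortho-Claisen shift. This should give (2R,3R)-5-hydroxy-2-[4-hydroxy-3-(3-methylbut-2-en-1-yl)phenyl]-3,7-bis(methoxymethoxy)chroman-4-one F1. Methylation of the free 4'-phenol (MeI, K2CO3, acetone, rt) should give (2R,3R)-5-hydroxy-2-[4-methoxy-3-(3-methylbut-2-en-1-yl)phenyl]-3,7-bis(methoxymethoxy)chroman-4-one F2. Mitsunobu reaction with 9 (PPh3, DIAD, THF) should give (2R,3R)-2-[4-methoxy-3-(3-methylbut-2-en-1-yl)phenyl]-3,7-bis(methoxymethoxy)-5-(3-methylbut-2-en-1-yloxy)chroman-4-one F3. The europium-catalysed Claisen–Cope rearrangement on ring A alone (Eu(fod)3, NaHCO3, PhCl, 85 °C) then brings the material back to the route at 17.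

Step 2. DBU may open ring C through the 4'-phenoxide (quinone methide) or enolise C3, which would erode the C2/C3 configuration, and some alkylation may occur at O5 or O3. Fallback: a base-free, palladium-catalysed decarboxylative O-allylation installs the 1,1-dimethylallyl ether directly. It sets out from 3. The reagent tert-butyl 2-methylbut-3-en-2-yl carbonate F4 is made from 2-methylbut-3-en-2-ol, n-BuLi and di-tert-butyl dicarbonate in THF. Treatment of 3 with F4 and Pd(PPh3)4 (a zerovalent palladium complex) in THF at 0 °C should give the branched tertiary ether as the kinetic product, since the phenoxide attacks the more substituted terminus of the π-allyl complex. The fallback comes back to the route at 7 and makes step 3 unnecessary.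

Step 8. The aliphatic acetal on O3 cleaves slowly, and during that time the liberated 7-OH may add to the C8 prenyl alkene (chroman closure) or HCl/MeOH may add to the alkenes. Fallback: O3 is carried as a triethylsilyl ether, which falls off under much weaker acid. It sets out from 7. Silylation (Et3SiCl, imidazole, DMF, 0 °C) should give (2R,3R)-5-hydroxy-7-(methoxymethoxy)-2-[4-(2-methylbut-3-en-2-yloxy)phenyl]-3-(triethylsilyloxy)chroman-4-one F5. Mitsunobu reaction with 9 should give (2R,3R)-7-(methoxymethoxy)-2-[4-(2-methylbut-3-en-2-yloxy)phenyl]-5-(3-methylbut-2-en-1-yloxy)-3-(triethylsilyloxy)chroman-4-one F6. The tandem rearrangement under the conditions of step 6 should give (2R,3R)-5-hydroxy-2-[4-hydroxy-3-(3-methylbut-2-en-1-yl)phenyl]-7-(methoxymethoxy)-8-(3-methylbut-2-en-1-yl)-3-(triethylsilyloxy)chroman-4-one F7. Methylation (MeI, K2CO3, acetone, rt) should give (2R,3R)-5-hydroxy-2-[4-methoxy-3-(3-methylbut-2-en-1-yl)phenyl]-7-(methoxymethoxy)-8-(3-methylbut-2-en-1-yl)-3-(triethylsilyloxy)chroman-4-one F8. Brief treatment with 1 M aq HCl in MeOH at rt should remove the silyl ether and the aryl acetal and comes back to the route at 18.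

**Further compounds**

F1 | step 6 | (2R,3R)-5-hydroxy-2-[4-hydroxy-3-(3-methylbut-2-en-1-yl)phenyl]-3,7-bis(methoxymethoxy)chroman-4-one | Oc1ccc([C@H]2Oc3cc(OCOC)cc(O)c3C(=O)[C@@H]2OCOC)cc1CC=C(C)C
F2 | step 6 | (2R,3R)-5-hydroxy-2-[4-methoxy-3-(3-methylbut-2-en-1-yl)phenyl]-3,7-bis(methoxymethoxy)chroman-4-one | COc1ccc([C@H]2Oc3cc(OCOC)cc(O)c3C(=O)[C@@H]2OCOC)cc1CC=C(C)C
F3 | step 6 | (2R,3R)-2-[4-methoxy-3-(3-methylbut-2-en-1-yl)phenyl]-3,7-bis(methoxymethoxy)-5-(3-methylbut-2-en-1-yloxy)chroman-4-one | COc1ccc([C@H]2Oc3cc(OCOC)cc(OCC=C(C)C)c3C(=O)[C@@H]2OCOC)cc1CC=C(C)C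
F4 | step 2 | tert-butyl 2-methylbut-3-en-2-yl carbonate | C=CC(C)(C)OC(=O)OC(C)(C)C
F5 | step 8 | (2R,3R)-5-hydroxy-7-(methoxymethoxy)-2-[4-(2-methylbut-3-en-2-yloxy)phenyl]-3-(triethylsilyloxy)chroman-4-one | C=CC(C)(C)Oc1ccc([C@H]2Oc3cc(OCOC)cc(O)c3C(=O)[C@@H]2O[Si](CC)(CC)CC)cc1
F6 | step 8 | (2R,3R)-7-(methoxymethoxy)-2-[4-(2-methylbut-3-en-2-yloxy)phenyl]-5-(3-methylbut-2-en-1-yloxy)-3-(triethylsilyloxy)chroman-4-one | C=CC(C)(C)Oc1ccc([C@H]2Oc3cc(OCOC)cc(OCC=C(C)C)c3C(=O)[C@@H]2O[Si](CC)(CC)CC)cc1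
F7 | step 8 | (2R,3R)-5-hydroxy-2-[4-hydroxy-3-(3-methylbut-2-en-1-yl)phenyl]-7-(methoxymethoxy)-8-(3-methylbut-2-en-1-yl)-3-(triethylsilyloxy)chroman-4-one | Oc1ccc([C@H]2Oc3c(CC=C(C)C)c(OCOC)cc(O)c3C(=O)[C@@H]2O[Si](CC)(CC)CC)cc1CC=C(C)C
F8 | step 8 | (2R,3R)-5-hydroxy-2-[4-methoxy-3-(3-methylbut-2-en-1-yl)phenyl]-7-(methoxymethoxy)-8-(3-methylbut-2-en-1-yl)-3-(triethylsilyloxy)chroman-4-one | COc1ccc([C@H]2Oc3c(CC=C(C)C)c(OCOC)cc(O)c3C(=O)[C@@H]2O[Si](CC)(CC)CC)cc1CC=C(C)C
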